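**Plan**

1. Retrosynthetic cuts, in order: the two MOM ethers on the ring-A catechol; the O1–C2 bond of the pyran (back to a prenyl on C4a); the aryl–CH2 bonds of the ring-A prenyls (C6, then C2) and of the ring-B prenyl; the biaryl bond C7–C1.
2. Enabling feature: the pyran atoms O1, C2, C3 and C4 are an oxidatively cyclised prenyl on C4a, which lies between two equivalent hydroxyls (on C5 and C8a) of a symmetric 5-arylresorcinol (ring B). With the ring-A catechol capped, this is the only prenyl with a free ortho hydroxyl.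
3. Forward: both benzene rings are bought and joined by Suzuki coupling. The ring-B prenyl enters by directed ortho-lithiation, the ring-A prenyls from O3 by Claisen (C2) and para-Claisen–Cope (C6) shifts. The pyran, the only ring built, closes in step 13, and the MOM groups leave last.
4. Numbering of intermediates: biphenyl numbering, ring A unprimed (C1 on the axis, O3, O4), ring B primed (C4′ becomes C4a, O3′/O5′ become the oxygens on C5 and C8a).
5. Stereochemistry: none to set. The target has no stereocentre and its biaryl axis is not stereogenic (ring B has hydrogen at both ortho positions), so the compound is achiral and no asymmetric step is needed.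

Key step: step 13

**Route**

Step 1
Reactants: 1 5-bromoresorcinol; 2 2-(trimethylsilyl)ethoxymethyl chloride (SEMCl)
Product: 3 1-bromo-3,5-bis{[2-(trimethylsilyl)ethoxy]methoxy}benzene
Conditions: NaH (2.4 equiv), SEMCl (2.3 equiv), DMF, 0 °C → rt
Reagents that add atoms: 2-(trimethylsilyl)ethoxymethyl chloride, C[Si](C)(C)CCOCCl
Why: Williamson O-alkylation of the bis-phenoxide; SEM is chosen because, like MOM, it directs ortho-lithiation, yet it is cleaved by fluoride and is therefore orthogonal to the MOM ethers of ring A.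

Step 2
Reactants: 3 1-bromo-3,5-bis{[2-(trimethylsilyl)ethoxy]methoxy}benzene; 4 bis(pinacolato)diboron
Product: 5 2-(3,5-bis{[2-(trimethylsilyl)ethoxy]methoxy}phenyl)-4,4,5,5-tetramethyl-1,3,2-dioxaborolane
Conditions: Pd(dppf)Cl2·CH2Cl2 (3 mol %), KOAc, 1,4-dioxane, 90 °C
Reagents that add atoms: bis(pinacolato)diboron, CC1(C)OB(OC1(C)C)B1OC(C)(C)C(C)(C)O1
Why: Miyaura borylation of an unhindered aryl bromide; the acetal ethers are inert to Pd(0) and acetate.

Step 3
Reactants: 6 5-bromosalicylaldehyde; 7 chloromethyl methyl ether (MOMCl)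
Product: 8 5-bromo-2-(methoxymethoxy)benzaldehyde
Conditions: MOMCl (1.3 equiv), K2CO3, acetone, rt
Reagents that add atoms: chloromethyl methyl ether, COCCl
Why: Williamson O-alkylation of the salicylaldehyde phenol with MOMCl, which marks the oxygen that becomes O4 (para to bromine) as different from the oxygen that the next step creates at O3.

Step 4
Reactants: 8 5-bromo-2-(methoxymethoxy)benzaldehyde; 9 3-chloroperoxybenzoic acid (mCPBA)
Product: 11 5-bromo-2-(methoxymethoxy)phenol, via 5-bromo-2-(methoxymethoxy)phenyl formate 10 (not isolated)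
Conditions: mCPBA (1.3 equiv), CH2Cl2, rt; wash (aq NaHCO3/Na2S2O3); then K2CO3, MeOH, rt
Reagents that add atoms: 3-chloroperoxybenzoic acid, OOC(=O)c1cccc(Cl)c1
Why: Dakin-type Baeyer–Villiger oxidation: the electron-rich ortho-alkoxyaryl group migrates in the Criegee intermediate to give aryl formate 10, whose methanolysis frees the O3 phenol without touching the MOM acetal.

Step 5
Reactants: 11 5-bromo-2-(methoxymethoxy)phenol; 5 2-(3,5-bis{[2-(trimethylsilyl)ethoxy]methoxy}phenyl)-4,4,5,5-tetramethyl-1,3,2-dioxaborolane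
Product: 12 4-(methoxymethoxy)-3′,5′-bis{[2-(trimethylsilyl)ethoxy]methoxy}biphenyl-3-ol
Conditions: Pd(dppf)Cl2·CH2Cl2 (4 mol %), K2CO3 (3 equiv), 1,4-dioxane/H2O (4:1), 85 °C
Reagents that add atoms: none
Why: Suzuki–Miyaura coupling of an unhindered aryl bromide with an unhindered arylboronate forms the biaryl bond C1–C1′; the free phenol (as phenoxide) and the SEM and MOM acetals tolerate aqueous carbonate.

Step 6
Reactants: 12 4-(methoxymethoxy)-3′,5′-bis{[2-(trimethylsilyl)ethoxy]methoxy}biphenyl-3-ol; 13 prenyl bromide (1-bromo-3-methylbut-2-ene)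
Product: 15 4-(methoxymethoxy)-4′-(3-methylbut-2-en-1-yl)-3′,5′-bis{[2-(trimethylsilyl)ethoxy]methoxy}biphenyl-3-ol, via lithium 4′-lithio-4-(methoxymethoxy)-3′,5′-bis{[2-(trimethylsilyl)ethoxy]methoxy}biphenyl-3-olate 14 (not isolated)
Conditions: n-BuLi (2.2 equiv), THF, 0 °C; then CuBr·SMe2 (10 mol %), prenyl bromide (1.1 equiv), −78 → 0 °C; H2O
Reagents that add atoms: prenyl bromide, CC(C)=CCBr
Why: Directed ortho-metalation: the first equivalent of n-BuLi makes the O3 phenoxide, which deactivates ring A, and the second lithiates C4′ between the two cooperating OSEM groups to give 14, whose copper-catalysed SN2 allylation with prenyl bromide installs the linear prenyl regiospecifically between the ring-B oxygens.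

Step 7
Reactants: 15 4-(methoxymethoxy)-4′-(3-methylbut-2-en-1-yl)-3′,5′-bis{[2-(trimethylsilyl)ethoxy]methoxy}biphenyl-3-ol; 16 3-chloro-3-methylbut-1-yne
Product: 17 4-(methoxymethoxy)-3-[(2-methylbut-3-yn-2-yl)oxy]-4′-(3-methylbut-2-en-1-yl)-3′,5′-bis{[2-(trimethylsilyl)ethoxy]methoxy}biphenyl
Conditions: 3-chloro-3-methylbut-1-yne (2 equiv), DBU, CuCl2·2H2O (1 mol %), MeCN, 0 °C
Reagents that add atoms: 3-chloro-3-methylbut-1-yne, C#CC(C)(C)Cl
Why: Copper-catalysed propargylic substitution of the tertiary chloride by the phenoxide (via a copper acetylide) is the standard entry to hindered aryl 1,1-dimethylpropargyl ethers, and O3 is the only free hydroxyl.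

Step 8
Reactants: 17 4-(methoxymethoxy)-3-[(2-methylbut-3-yn-2-yl)oxy]-4′-(3-methylbut-2-en-1-yl)-3′,5′-bis{[2-(trimethylsilyl)ethoxy]methoxy}biphenyl
Product: 19 4-(methoxymethoxy)-2,4′-bis(3-methylbut-2-en-1-yl)-3′,5′-bis{[2-(trimethylsilyl)ethoxy]methoxy}biphenyl-3-ol, via 4-(methoxymethoxy)-3-[(2-methylbut-3-en-2-yl)oxy]-4′-(3-methylbut-2-en-1-yl)-3′,5′-bis{[2-(trimethylsilyl)ethoxy]methoxy}biphenyl 18 (not isolated)
Conditions: H2 (1 atm), Lindlar catalyst, quinoline, toluene, rt; filter; then 120 °C (sealed tube)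
Reagents that add atoms: none
Why: Lindlar semihydrogenation gives the 1,1-dimethylallyl ether 18 (the trisubstituted prenyl alkene is not reduced), and aromatic Claisen rearrangement then delivers the allyl unit with inversion, i.e. as a linear prenyl, to C2, the only ortho position of O3 that carries hydrogen (C4 bears OMOM).

Step 9
Reactants: 19 4-(methoxymethoxy)-2,4′-bis(3-methylbut-2-en-1-yl)-3′,5′-bis{[2-(trimethylsilyl)ethoxy]methoxy}biphenyl-3-ol; 13 prenyl bromide
Product: 20 4-(methoxymethoxy)-2,4′-bis(3-methylbut-2-en-1-yl)-3-[(3-methylbut-2-en-1-yl)oxy]-3′,5′-bis{[2-(trimethylsilyl)ethoxy]methoxy}biphenyl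
Conditions: prenyl bromide (1.5 equiv), K2CO3, DMF, rt → 40 °C
Reagents that add atoms: prenyl bromide, CC(C)=CCBr
Why: Williamson O-prenylation of the O3 phenol, the only acidic site.

Step 10
Reactants: 20 4-(methoxymethoxy)-2,4′-bis(3-methylbut-2-en-1-yl)-3-[(3-methylbut-2-en-1-yl)oxy]-3′,5′-bis{[2-(trimethylsilyl)ethoxy]methoxy}biphenyl
Product: 22 4-(methoxymethoxy)-2,6,4′-tris(3-methylbut-2-en-1-yl)-3′,5′-bis{[2-(trimethylsilyl)ethoxy]methoxy}biphenyl-3-ol, via the C4 ortho-dienone 21 (not isolated)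
Conditions: N,N-diethylaniline, 190 °C, Ar (sealed tube)
Reagents that add atoms: none
Why: para-Claisen–Cope rearrangement: with both ortho positions of O3 substituted, the [3,3] shift gives an ortho-dienone that cannot enolise (drawn as 21, the shift onto C4, which places the 2-methylbut-3-en-2-yl group beside the OMOM group) and passes the allyl unit on by a Cope [3,3] shift to C6, the double inversion returning a linear prenyl, after which tautomerisation restores the phenol.

Step 11
Reactants: 22 4-(methoxymethoxy)-2,6,4′-tris(3-methylbut-2-en-1-yl)-3′,5′-bis{[2-(trimethylsilyl)ethoxy]methoxy}biphenyl-3-ol; 7 chloromethyl methyl ether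
Product: 23 3,4-bis(methoxymethoxy)-2,6,4′-tris(3-methylbut-2-en-1-yl)-3′,5′-bis{[2-(trimethylsilyl)ethoxy]methoxy}biphenyl
Conditions: NaH, MOMCl, THF–DMF, 0 °C → rt
Reagents that add atoms: chloromethyl methyl ether, COCCl
Why: O-alkylation of the hindered O3 phenoxide with MOMCl caps ring A as the bis-MOM catechol that the oxidation in step 13 requires.

Step 12
Reactants: 23 3,4-bis(methoxymethoxy)-2,6,4′-tris(3-methylbut-2-en-1-yl)-3′,5′-bis{[2-(trimethylsilyl)ethoxy]methoxy}biphenyl
Product: 24 3,4-bis(methoxymethoxy)-2,6,4′-tris(3-methylbut-2-en-1-yl)biphenyl-3′,5′-diol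
Conditions: TBAF (1 M in THF, 8 equiv), DMPU, 60 °C, Ar; aq NH4Cl
Reagents that add atoms: none
Why: Fluoride attack at silicon triggers β-elimination of each SEM group (fluorotrimethylsilane, ethene, then loss of formaldehyde from the hemiacetal), while aryl MOM ethers and the prenyl groups are inert to fluoride, so only the ring-B hydroxyls are freed.

Step 13
Reactants: 24 3,4-bis(methoxymethoxy)-2,6,4′-tris(3-methylbut-2-en-1-yl)biphenyl-3′,5′-diol
Product: 26 7-[3,4-bis(methoxymethoxy)-2,6-bis(3-methylbut-2-en-1-yl)phenyl]-2,2-dimethyl-2H-chromen-5-ol, via the ring-B vinyl o-quinone methide 25 (not isolated)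
Conditions: chloranil (1.1 equiv), toluene, 85 °C, Ar, dark
Reagents that add atoms: none
Why: Chloranil forms a charge-transfer complex with the electron-rich resorcinol ring B and removes the phenolic hydrogen and then a hydrogen of the benzylic, allylic CH2 (net hydride loss), giving the vinyl o-quinone methide 25, which closes by thermal oxa-6π electrocyclisation (oxygen to the CMe2 terminus, forming O1–C2) and so restores the aromaticity of ring B. The closest known reaction type is the quinone (chloranil or DDQ) dehydrogenative cyclisation of ortho-prenylphenols to 2,2-dimethyl-2H-chromenes, as in the cannabigerol-to-cannabichromene conversion. The pyran closes in a six-membered pericyclic (disrotatory oxa-6π) mode, and no stereocentre arises because C2 carries two methyl groups. The step needs chemoselectivity among three prenyls and regioselectivity between two oxygens: only the ring-B prenyl has a free ortho hydroxyl (ring A is capped as MOM ethers and cannot form a quinone methide, and the weak oxidant chloranil spares its benzylic CH2 groups), and the two ring-B hydroxyls are equivalent by symmetry, so either closure gives 26.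

Step 14
Reactants: 26 7-[3,4-bis(methoxymethoxy)-2,6-bis(3-methylbut-2-en-1-yl)phenyl]-2,2-dimethyl-2H-chromen-5-ol
Product: 27 clusiachromene D, 4-(5-hydroxy-2,2-dimethyl-2H-chromen-7-yl)-3,5-bis(3-methylbut-2-en-1-yl)benzene-1,2-diol
Conditions: ZnBr2 (2.2 equiv), n-PrSH (4 equiv), CH2Cl2, 0 °C, 10 min, Ar
Reagents that add atoms: none
Why: Zinc bromide-assisted thiolysis of the MOM acetals (the thiol captures the methoxymethyl cation) is complete within minutes at 0 °C, before acid-promoted addition of the new O3–H to the C2 prenyl or to the chromene alkene can compete.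

**Compound list**

1 | 5-bromoresorcinol | Oc1cc(O)cc(Br)c1 | starting material
2 | 2-(trimethylsilyl)ethoxymethyl chloride | C[Si](C)(C)CCOCCl | starting material
3 | 1-bromo-3,5-bis{[2-(trimethylsilyl)ethoxy]methoxy}benzene | Brc1cc(OCOCC[Si](C)(C)C)cc(OCOCC[Si](C)(C)C)c1 | intermediate
4 | bis(pinacolato)diboron | CC1(C)OB(OC1(C)C)B1OC(C)(C)C(C)(C)O1 | starting material
5 | 2-(3,5-bis{[2-(trimethylsilyl)ethoxy]methoxy}phenyl)-4,4,5,5-tetramethyl-1,3,2-dioxaborolane | CC1(C)OB(OC1(C)C)c1cc(OCOCC[Si](C)(C)C)cc(OCOCC[Si](C)(C)C)c1 | intermediate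
6 | 5-bromosalicylaldehyde | O=Cc1cc(Br)ccc1O | starting material
7 | chloromethyl methyl ether | COCCl | starting material
8 | 5-bromo-2-(methoxymethoxy)benzaldehyde | O=Cc1cc(Br)ccc1OCOC | intermediate
9 | 3-chloroperoxybenzoic acid | OOC(=O)c1cccc(Cl)c1 | starting material
10 | 5-bromo-2-(methoxymethoxy)phenyl formate | O=COc1cc(Br)ccc1OCOC | intermediate (not isolated)
11 | 5-bromo-2-(methoxymethoxy)phenol | Oc1cc(Br)ccc1OCOC | intermediate
12 | 4-(methoxymethoxy)-3′,5′-bis(SEM-oxy)biphenyl-3-ol | COCOc1ccc(cc1O)-c1cc(OCOCC[Si](C)(C)C)cc(OCOCC[Si](C)(C)C)c1 | intermediate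
13 | prenyl bromide | CC(C)=CCBr | starting material
14 | lithium 4′-lithio-4-(methoxymethoxy)-3′,5′-bis(SEM-oxy)biphenyl-3-olate | [Li]Oc1cc(ccc1OCOC)-c1cc(OCOCC[Si](C)(C)C)c([Li])c(OCOCC[Si](C)(C)C)c1 | intermediate (not isolated)
15 | 4-(methoxymethoxy)-4′-prenyl-3′,5′-bis(SEM-oxy)biphenyl-3-ol | COCOc1ccc(cc1O)-c1cc(OCOCC[Si](C)(C)C)c(CC=C(C)C)c(OCOCC[Si](C)(C)C)c1 | intermediate
16 | 3-chloro-3-methylbut-1-yne | C#CC(C)(C)Cl | starting material
17 | 3-(1,1-dimethylpropargyl) ether of 15 | COCOc1ccc(cc1OC(C)(C)C#C)-c1cc(OCOCC[Si](C)(C)C)c(CC=C(C)C)c(OCOCC[Si](C)(C)C)c1 | intermediate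
18 | 3-(1,1-dimethylallyl) ether of 15 | COCOc1ccc(cc1OC(C)(C)C=C)-c1cc(OCOCC[Si](C)(C)C)c(CC=C(C)C)c(OCOCC[Si](C)(C)C)c1 | intermediate (not isolated)
19 | 4-(methoxymethoxy)-2,4′-diprenyl-3′,5′-bis(SEM-oxy)biphenyl-3-ol | COCOc1ccc(-c2cc(OCOCC[Si](C)(C)C)c(CC=C(C)C)c(OCOCC[Si](C)(C)C)c2)c(CC=C(C)C)c1O | intermediate
20 | 4-(methoxymethoxy)-2,4′-diprenyl-3-(prenyloxy)-3′,5′-bis(SEM-oxy)biphenyl | COCOc1ccc(-c2cc(OCOCC[Si](C)(C)C)c(CC=C(C)C)c(OCOCC[Si](C)(C)C)c2)c(CC=C(C)C)c1OCC=C(C)C | intermediate
21 | C4 ortho-dienone from the [3,3] shift onto C4 (racemic): 6-(methoxymethoxy)-6-(2-methylbut-3-en-2-yl)-2-prenyl-3-[4-prenyl-3,5-bis(SEM-oxy)phenyl]cyclohexa-2,4-dien-1-one | O=C1C(CC=C(C)C)=C(c2cc(OCOCC[Si](C)(C)C)c(CC=C(C)C)c(OCOCC[Si](C)(C)C)c2)C=CC1(OCOC)C(C)(C)C=C | intermediate (not isolated)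
22 | 4-(methoxymethoxy)-2,6,4′-triprenyl-3′,5′-bis(SEM-oxy)biphenyl-3-ol | COCOc1cc(CC=C(C)C)c(-c2cc(OCOCC[Si](C)(C)C)c(CC=C(C)C)c(OCOCC[Si](C)(C)C)c2)c(CC=C(C)C)c1O | intermediate
23 | 3,4-bis(methoxymethoxy)-2,6,4′-triprenyl-3′,5′-bis(SEM-oxy)biphenyl | COCOc1cc(CC=C(C)C)c(-c2cc(OCOCC[Si](C)(C)C)c(CC=C(C)C)c(OCOCC[Si](C)(C)C)c2)c(CC=C(C)C)c1OCOC | intermediate
24 | 3,4-bis(methoxymethoxy)-2,6,4′-triprenylbiphenyl-3′,5′-diol (key-step precursor) | COCOc1cc(CC=C(C)C)c(-c2cc(O)c(CC=C(C)C)c(O)c2)c(CC=C(C)C)c1OCOC | intermediate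
25 | ring-B vinyl o-quinone methide: 3-[3,4-bis(methoxymethoxy)-2,6-diprenylphenyl]-5-hydroxy-6-(3-methylbut-2-en-1-ylidene)cyclohexa-2,4-dien-1-one, side chain cis to the carbonyl | COCOc1cc(CC=C(C)C)c(C2=CC(=O)/C(=C\C=C(C)C)C(O)=C2)c(CC=C(C)C)c1OCOC | intermediate (not isolated)
26 | 7-[3,4-bis(methoxymethoxy)-2,6-diprenylphenyl]-2,2-dimethyl-2H-chromen-5-ol (key-step product) | CC(C)=CCc1cc(OCOC)c(OCOC)c(CC=C(C)C)c1-c1cc(O)c2c(c1)OC(C)(C)C=C2 | intermediate
27 | clusiachromene D | CC(C)=CCc1cc(O)c(O)c(CC=C(C)C)c1-c1cc(O)c2c(c1)OC(C)(C)C=C2 | target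

**Totals and risks**

Total step count: 14. Longest linear sequence: 12 steps (steps 1, 2 and 5–14, or equally steps 3, 4 and 5–14).

Steps most likely to fail:

Step 13 (key step). Hydride abstraction may be unselective or go too far: oxidation at the benzylic positions of the electron-rich ring A, addition of the quinone or its hydroquinone to the quinone methide, or further oxidation of the product chromenol. The fallback sets out from 24 and returns at 26 by electrophilic rather than oxidative activation. N-(Phenylseleno)phthalimide with catalytic camphorsulfonic acid in CH2Cl2 at −40 °C should effect 6-endo (Markovnikov) selenoetherification of the only prenyl that has a free internal oxygen nucleophile, giving 7-[3,4-bis(methoxymethoxy)-2,6-diprenylphenyl]-2,2-dimethyl-3-(phenylselanyl)chroman-5-ol F1 (racemic). Oxidation of the selenide with mCPBA (1 equiv) at −78 °C should give 7-[3,4-bis(methoxymethoxy)-2,6-diprenylphenyl]-2,2-dimethyl-3-(phenylseleninyl)chroman-5-ol F2 (the selenoxide, a mixture of diastereomers, not isolated). Warming with i-Pr2NH should then cause its syn-elimination toward C4 (C2 has no hydrogen) and deliver 26.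

Step 10. At 190 °C the prenyl ether may fragment with loss of isoprene (returning 19), or the C2 prenyl may take part in the Cope shift and scramble linear and reverse prenyl groups. The fallback sets out from 19 and returns at 22 through an unsubstituted allyl group, whose rearrangement is cleaner. O-Allylation (allyl bromide, K2CO3, DMF) should give 3-(allyloxy)-4-(methoxymethoxy)-2,4′-diprenyl-3′,5′-bis(SEM-oxy)biphenyl F3. Its para-Claisen rearrangement (N,N-diethylaniline, 190 °C) should pass through 6-allyl-6-(methoxymethoxy)-2-prenyl-3-[4-prenyl-3,5-bis(SEM-oxy)phenyl]cyclohexa-2,4-dien-1-one F4 (the ortho-dienone, racemic, not isolated) and give 6-allyl-4-(methoxymethoxy)-2,4′-diprenyl-3′,5′-bis(SEM-oxy)biphenyl-3-ol F5. Cross-metathesis with 2-methylbut-2-ene (Grubbs second-generation catalyst, CH2Cl2, 40 °C) then turns the terminal allyl into prenyl, the existing trisubstituted prenyls being left unchanged, to give 22.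

Step 14. The Lewis acid and thiol may trigger addition of the freed O3–H to the C2 prenyl (chroman formation) or addition of thiol or proton to the chromene alkene, and the free catechol may air-oxidise during work-up. The fallback sets out from 26 and returns at 27 by silyl transfer under buffered, non-protic conditions. TMSOTf with excess 2,2′-bipyridyl in CH2Cl2 at 0 °C converts aryl MOM ethers, through a bipyridinium salt of the methoxymethyl group, into aryl trimethylsilyl ethers. With the C5 hydroxyl silylated as well, this should give the tris(trimethylsilyl) ether of clusiachromene D F6, and addition of water hydrolyses the three silyl ethers to 27.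

**Further compounds**

F1 | step 13 | 7-[3,4-bis(methoxymethoxy)-2,6-diprenylphenyl]-2,2-dimethyl-3-(phenylselanyl)chroman-5-ol (racemic) | CC(C)=CCc1cc(OCOC)c(OCOC)c(CC=C(C)C)c1-c1cc(O)c2c(c1)OC(C)(C)C(C2)[Se]c1ccccc1
F2 | step 13 | 7-[3,4-bis(methoxymethoxy)-2,6-diprenylphenyl]-2,2-dimethyl-3-(phenylseleninyl)chroman-5-ol (mixture of diastereomers) | CC(C)=CCc1cc(OCOC)c(OCOC)c(CC=C(C)C)c1-c1cc(O)c2c(c1)OC(C)(C)C(C2)[Se](=O)c1ccccc1
F3 | step 10 | 3-(allyloxy)-4-(methoxymethoxy)-2,4′-diprenyl-3′,5′-bis(SEM-oxy)biphenyl | COCOc1ccc(-c2cc(OCOCC[Si](C)(C)C)c(CC=C(C)C)c(OCOCC[Si](C)(C)C)c2)c(CC=C(C)C)c1OCC=C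
F4 | step 10 | 6-allyl-6-(methoxymethoxy)-2-prenyl-3-[4-prenyl-3,5-bis(SEM-oxy)phenyl]cyclohexa-2,4-dien-1-one (racemic) | O=C1C(CC=C(C)C)=C(c2cc(OCOCC[Si](C)(C)C)c(CC=C(C)C)c(OCOCC[Si](C)(C)C)c2)C=CC1(OCOC)CC=C
F5 | step 10 | 6-allyl-4-(methoxymethoxy)-2,4′-diprenyl-3′,5′-bis(SEM-oxy)biphenyl-3-ol | COCOc1cc(CC=C)c(-c2cc(OCOCC[Si](C)(C)C)c(CC=C(C)C)c(OCOCC[Si](C)(C)C)c2)c(CC=C(C)C)c1O
F6 | step 14 | tris(trimethylsilyl) ether of clusiachromene D | CC(C)=CCc1cc(O[Si](C)(C)C)c(O[Si](C)(C)C)c(CC=C(C)C)c1-c1cc(O[Si](C)(C)C)c2c(c1)OC(C)(C)C=C2
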